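The target is a cis-fused Δ8-drimane (C5–H and C10–CH3 on the same face) carrying a dienyl butenolide arm. Everything rests on the C9–C10 bond, which joins the tetrasubstituted C8=C9 alkene of ring B to the quaternary C10. An intramolecular Heck reaction of a ketone-derived 1,1-dibromoalkene onto the trisubstituted alkene of an (R)-α-ionone-derived ring A closes ring B in one operation: it forms C9–C10, sets C10 cis to the existing C5 stereocentre, fixes the C8=C9 alkene and leaves a C9–Br handle. The precursor is a monocyclic dibromodiene; the side chain is then grown from C9 by oxirane opening, Horner–Wadsworth–Emmons olefination and a final Suzuki coupling with 4-bromobutenolide.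

Key step: step 3

Numbering used: ring A = C1–C5 and C10 (gem-dimethyl at C4, angular methyl at C10); ring B = C5–C10 (methyl at C8); side chain C11, C12, C13 (bearing CH2OH), C14, C15, C16, then the butenolide.
Remark on the structure: the two ring-fusion descriptors place C5–H and C10–CH3 on the same face, so the decalin is cis-fused, (4aR,8aS) in naphthalene numbering.
Assumption: (R)-(+)-α-ionone of high enantiomeric purity (the natural enantiomer) is taken as purchasable; its ring stereocentre becomes C5 of the target.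

Step 1
Reactants: 1 (R)-α-ionone
Product: 3 4-[(1R)-2,6,6-trimethylcyclohex-2-en-1-yl]butan-2-one, via triethylsilyl enol ether 2 (not isolated)
Conditions: Et3SiH, RhCl(PPh3)3 (1 mol%), benzene, 60 °C; then 1 M HCl, THF, rt
Reagents that add atoms: none
Why: Rhodium-catalysed 1,4-hydrosilylation of the enone (conjugate reduction) gives silyl enol ether 2, whose mild hydrolysis releases the saturated methyl ketone; the isolated ring alkene is not an acceptor and the C5 stereocentre is untouched under these neutral conditions.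

Step 2
Reactants: 3 4-[(1R)-2,6,6-trimethylcyclohex-2-en-1-yl]butan-2-one
Product: 4 (6R)-6-(4,4-dibromo-3-methylbut-3-en-1-yl)-1,5,5-trimethylcyclohex-1-ene
Conditions: CBr4, PPh3, Zn dust, CH2Cl2, rt; then 3, toluene, 80 °C
Reagents that add atoms: carbon tetrabromide, BrC(Br)(Br)Br
Why: Ramirez dibromo-olefination (first stage of the Corey–Fuchs sequence) of the unhindered methyl ketone by the ylide Ph3P=CBr2 made in the flask, zinc keeping bromophosphonium species and HBr away from the ring alkene; because C9 carries two identical bromines the tetrasubstituted alkene has no geometry to control.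

Step 3
Reactants: 4 (6R)-6-(4,4-dibromo-3-methylbut-3-en-1-yl)-1,5,5-trimethylcyclohex-1-ene
Product: 5 (4aR,8aS)-1-bromo-2,5,5,8a-tetramethyl-3,4,4a,5,6,8a-hexahydronaphthalene
Conditions: Pd[P(t-Bu)3]2 (10 mol%), Cy2NMe, toluene, 100 °C
Reagents that add atoms: none
Why: Zerovalent palladium inserts into the C9–Br bond that lies cis to the C7 tether, the resulting alkenylpalladium bromide adds syn across the C10=C1 double bond of ring A and β-hydride elimination towards C2 releases the diene, the liberated HBr being taken up by the amine. The closest known reaction type is the intramolecular Mizoroki–Heck cyclisation that builds a quaternary centre on a 1-methylcyclohexene, here run on a 1,1-dibromoalkene with a bulky electron-rich phosphine under which C–Br oxidative addition is reversible. Ring B closes in the 6-exo-trig mode by formation of C9–C10, since 7-endo attack at C1 would need a tertiary alkylpalladium. The new stereocentre C10 is set by the resident C5 stereocentre: the four-centre insertion requires the C5 tether to be pseudoaxial on the ring A half-chair, a position already favoured by allylic strain with the C10 methyl group, so C9 is delivered to the face of C10 that carries C6 and C10–CH3 ends cis to C5–H. Site selectivity between the two bromines is needed and is secured because only the palladium species cis to the tether can cyclise, while the other reverts by C–Br reductive elimination. The remaining C9–Br bond, now flanked by C10 and the C8 methyl, and the tetrasubstituted C8=C9 alkene are expected to survive because re-insertion at this hindered position is slow and has no productive outlet.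

Step 4
Reactants: 5 (4aR,8aS)-1-bromo-2,5,5,8a-tetramethyl-3,4,4a,5,6,8a-hexahydronaphthalene
Product: 7 2-[(4aR,8aS)-2,5,5,8a-tetramethyl-3,4,4a,5,6,8a-hexahydronaphthalen-1-yl]ethan-1-ol, via alkenyllithium 6 (not isolated)
Conditions: t-BuLi (2.1 equiv), Et2O, −78 °C; then oxirane, −78 °C to rt; H2O
Reagents that add atoms: oxirane, C1CO1
Why: Bromine–lithium exchange at C9 followed by SN2 opening of oxirane by the alkenyllithium installs C11–C12 with a terminal hydroxyl; the alkenyl anion is held in ring B, so the C8=C9 alkene cannot isomerise and no stereocentre is formed.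

Step 5
Reactants: 7 2-[(4aR,8aS)-2,5,5,8a-tetramethyl-3,4,4a,5,6,8a-hexahydronaphthalen-1-yl]ethan-1-ol
Product: 8 2-[(4aR,8aS)-2,5,5,8a-tetramethyl-3,4,4a,5,6,7,8,8a-octahydronaphthalen-1-yl]ethan-1-ol
Conditions: H2 (1 atm), 5% Pd/C, EtOAc, rt
Reagents that add atoms: none
Why: Heterogeneous catalytic hydrogenation reduces the cis-disubstituted ring A alkene, while the tetrasubstituted C8=C9 alkene next to quaternary C10 should not be reduced; no stereocentre is created.

Step 6
Reactants: 8 2-[(4aR,8aS)-2,5,5,8a-tetramethyl-3,4,4a,5,6,7,8,8a-octahydronaphthalen-1-yl]ethan-1-ol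
Product: 9 (4aR,8aS)-1-(2-iodoethyl)-2,5,5,8a-tetramethyl-3,4,4a,5,6,7,8,8a-octahydronaphthalene
Conditions: PPh3, I2, imidazole, CH2Cl2, 0 °C to rt
Reagents that add atoms: iodine, [I][I]
Why: Appel-type iodination converts the primary alcohol into the iodide by SN2 displacement of the oxyphosphonium group under conditions that leave the alkene untouched.

Step 7
Reactants: 9 (4aR,8aS)-1-(2-iodoethyl)-2,5,5,8a-tetramethyl-3,4,4a,5,6,7,8,8a-octahydronaphthalene
Product: 10 ethyl 2-(diethoxyphosphoryl)-4-[(4aR,8aS)-2,5,5,8a-tetramethyl-3,4,4a,5,6,7,8,8a-octahydronaphthalen-1-yl]butanoate (both epimers at C2 of the butanoate)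
Conditions: NaH, DMF, 0 °C; then 9, 60 °C
Reagents that add atoms: triethyl phosphonoacetate, CCOC(=O)CP(=O)(OCC)OCC
Why: SN2 C-alkylation of the sodium salt of triethyl phosphonoacetate by the primary iodide forms the C12–C13 bond; the stabilised anion is too weakly basic for elimination, and the new phosphonate-bearing stereocentre is formed unselectively, which is immaterial because it becomes sp2 in step 8.

Step 8
Reactants: 10 ethyl 2-(diethoxyphosphoryl)-4-[(4aR,8aS)-2,5,5,8a-tetramethyl-3,4,4a,5,6,7,8,8a-octahydronaphthalen-1-yl]butanoate; 11 (2E)-3-(4,4,5,5-tetramethyl-1,3,2-dioxaborolan-2-yl)prop-2-enal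
Product: 12 ethyl (2E,4E)-2-{2-[(4aR,8aS)-2,5,5,8a-tetramethyl-3,4,4a,5,6,7,8,8a-octahydronaphthalen-1-yl]ethyl}-5-(4,4,5,5-tetramethyl-1,3,2-dioxaborolan-2-yl)penta-2,4-dienoate
Conditions: NaH, THF, 0 °C; then 11, 0 °C to rt
Reagents that add atoms: none
Why: Horner–Wadsworth–Emmons olefination of the α-alkylated phosphonate with the conjugated aldehyde should form the trisubstituted C13=C14 alkene with the ester trans to the alkenyl group (E), since reversible addition of the stabilised carbanion funnels through the less hindered oxaphosphetane; the (E)-alkenylboronate is carried through unchanged.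

Step 9
Reactants: 12 ethyl (2E,4E)-2-{2-[(4aR,8aS)-2,5,5,8a-tetramethyl-3,4,4a,5,6,7,8,8a-octahydronaphthalen-1-yl]ethyl}-5-(4,4,5,5-tetramethyl-1,3,2-dioxaborolan-2-yl)penta-2,4-dienoate
Product: 13 (2E,4E)-2-{2-[(4aR,8aS)-2,5,5,8a-tetramethyl-3,4,4a,5,6,7,8,8a-octahydronaphthalen-1-yl]ethyl}-5-(4,4,5,5-tetramethyl-1,3,2-dioxaborolan-2-yl)penta-2,4-dien-1-ol
Conditions: i-Bu2AlH (2.5 equiv), CH2Cl2, −78 °C; aq. Rochelle salt
Reagents that add atoms: none
Why: 1,2-Reduction of the conjugated ethyl ester by i-Bu2AlH at low temperature gives the allylic alcohol without touching the diene, whose geometry is retained, or the pinacol boronate.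

Step 10
Reactants: 13 (2E,4E)-2-{2-[(4aR,8aS)-2,5,5,8a-tetramethyl-3,4,4a,5,6,7,8,8a-octahydronaphthalen-1-yl]ethyl}-5-(4,4,5,5-tetramethyl-1,3,2-dioxaborolan-2-yl)penta-2,4-dien-1-ol; 14 4-bromofuran-2(5H)-one
Product: 15 4-[(1E,3E)-4-(hydroxymethyl)-6-[(4aR,8aS)-2,5,5,8a-tetramethyl-3,4,4a,5,6,7,8,8a-octahydronaphthalen-1-yl]hexa-1,3-dien-1-yl]furan-2(5H)-one (CNP0232848.3)
Conditions: PdCl2(dppf) (5 mol%), K3PO4, THF/H2O, 40 °C
Reagents that add atoms: none
Why: Suzuki–Miyaura coupling: fast oxidative addition of the electron-poor β-bromobutenolide, transmetalation of the alkenylboronate with retention of the E geometry and reductive elimination form the C16–butenolide bond under a mild phosphate base that the lactone and the free alcohol should tolerate.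

Compound list
1 | (R)-α-ionone, (3E)-4-[(1R)-2,6,6-trimethylcyclohex-2-en-1-yl]but-3-en-2-one | CC1=CCCC(C)(C)[C@H]1/C=C/C(C)=O | starting material
2 | triethyl({4-[(1R)-2,6,6-trimethylcyclohex-2-en-1-yl]but-2-en-2-yl}oxy)silane (enol ether geometry not controlled) | CC1=CCCC(C)(C)[C@H]1CC=C(C)O[Si](CC)(CC)CC | intermediate
3 | 4-[(1R)-2,6,6-trimethylcyclohex-2-en-1-yl]butan-2-one | CC1=CCCC(C)(C)[C@H]1CCC(C)=O | intermediate
4 | (6R)-6-(4,4-dibromo-3-methylbut-3-en-1-yl)-1,5,5-trimethylcyclohex-1-ene | CC1=CCCC(C)(C)[C@H]1CCC(C)=C(Br)Br | intermediate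
5 | (4aR,8aS)-1-bromo-2,5,5,8a-tetramethyl-3,4,4a,5,6,8a-hexahydronaphthalene (cis-fused) | CC1=C(Br)[C@@]2(C)C=CCC(C)(C)[C@H]2CC1 | intermediate
6 | [(4aR,8aS)-2,5,5,8a-tetramethyl-3,4,4a,5,6,8a-hexahydronaphthalen-1-yl]lithium | CC1=C([Li])[C@@]2(C)C=CCC(C)(C)[C@H]2CC1 | intermediate
7 | 2-[(4aR,8aS)-2,5,5,8a-tetramethyl-3,4,4a,5,6,8a-hexahydronaphthalen-1-yl]ethan-1-ol | CC1=C(CCO)[C@@]2(C)C=CCC(C)(C)[C@H]2CC1 | intermediate
8 | 2-[(4aR,8aS)-2,5,5,8a-tetramethyl-3,4,4a,5,6,7,8,8a-octahydronaphthalen-1-yl]ethan-1-ol | CC1=C(CCO)[C@@]2(C)CCCC(C)(C)[C@H]2CC1 | intermediate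
9 | (4aR,8aS)-1-(2-iodoethyl)-2,5,5,8a-tetramethyl-3,4,4a,5,6,7,8,8a-octahydronaphthalene | CC1=C(CCI)[C@@]2(C)CCCC(C)(C)[C@H]2CC1 | intermediate
10 | ethyl 2-(diethoxyphosphoryl)-4-[(4aR,8aS)-2,5,5,8a-tetramethyl-3,4,4a,5,6,7,8,8a-octahydronaphthalen-1-yl]butanoate (epimers at C2) | CC1=C(CCC(C(=O)OCC)P(=O)(OCC)OCC)[C@@]2(C)CCCC(C)(C)[C@H]2CC1 | intermediate
11 | (2E)-3-(4,4,5,5-tetramethyl-1,3,2-dioxaborolan-2-yl)prop-2-enal | O=C/C=C/B1OC(C)(C)C(C)(C)O1 | starting material
12 | ethyl (2E,4E)-2-{2-[(4aR,8aS)-2,5,5,8a-tetramethyl-3,4,4a,5,6,7,8,8a-octahydronaphthalen-1-yl]ethyl}-5-(4,4,5,5-tetramethyl-1,3,2-dioxaborolan-2-yl)penta-2,4-dienoate | CC1=C(CC/C(=C\C=C\B2OC(C)(C)C(C)(C)O2)C(=O)OCC)[C@@]2(C)CCCC(C)(C)[C@H]2CC1 | intermediate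
13 | (2E,4E)-2-{2-[(4aR,8aS)-2,5,5,8a-tetramethyl-3,4,4a,5,6,7,8,8a-octahydronaphthalen-1-yl]ethyl}-5-(4,4,5,5-tetramethyl-1,3,2-dioxaborolan-2-yl)penta-2,4-dien-1-ol | CC1=C(CC/C(=C\C=C\B2OC(C)(C)C(C)(C)O2)CO)[C@@]2(C)CCCC(C)(C)[C@H]2CC1 | intermediate
14 | 4-bromofuran-2(5H)-one | BrC1=CC(=O)OC1 | starting material
15 | 4-[(1E,3E)-4-(hydroxymethyl)-6-[(4aR,8aS)-2,5,5,8a-tetramethyl-3,4,4a,5,6,7,8,8a-octahydronaphthalen-1-yl]hexa-1,3-dien-1-yl]furan-2(5H)-one | CC1=C(CC/C(=C\C=C\C2=CC(=O)OC2)CO)[C@@]2(C)CCCC(C)(C)[C@H]2CC1 | target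

Total step count: 10. Longest linear sequence: 10 steps (1 to 15).

Steps most likely to fail

Step 3. Oxidative addition may take place mainly at the bromine cis to the methyl group, which cannot cyclise and may end in hydrodebromination; insertion into the trisubstituted ring alkene may be slow; facial control at C10 may be incomplete. Any migration of the new ring A double bond by Pd–H re-addition is harmless, because step 5 saturates it. The fallback is a radical closure of ring B that sets out from 3 and returns at 8. Ketone 3 is treated with ethynylmagnesium bromide (THF, 0 °C) to give 3-methyl-5-[(1R)-2,6,6-trimethylcyclohex-2-en-1-yl]pent-1-yn-3-ol F1 (carbinol epimers). Acylation (n-BuLi, ClCO2Me, THF, −78 °C) gives methyl 3-methyl-5-[(1R)-2,6,6-trimethylcyclohex-2-en-1-yl]pent-1-yn-3-yl carbonate F2. Palladium-catalysed alkoxycarbonylation of the propargylic carbonate (Pd(OAc)2, PPh3, CO 10 bar, MeOH, 50 °C) should give methyl 4-methyl-6-[(1R)-2,6,6-trimethylcyclohex-2-en-1-yl]hexa-2,3-dienoate F3 (allene axis not controlled). Metal-hydride hydrogen-atom transfer (Fe(acac)3, PhSiH3, EtOH, 60 °C) to the ring alkene would generate the tertiary C10 radical. This radical should attack the central allene carbon C9 in a 6-exo closure from the face of the pseudoaxial C5 tether; the cis fusion expected on this conformational argument would have to be verified. Reduction of the ester-stabilised allyl radical and protonation at C11 would give methyl 2-[(4aR,8aS)-2,5,5,8a-tetramethyl-3,4,4a,5,6,7,8,8a-octahydronaphthalen-1-yl]acetate F4 with ring A already saturated. LiAlH4 (Et2O, 0 °C) then gives 8.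

Step 4. The hindered alkenyllithium at C9 may be protonated or may open oxirane too slowly, returning debrominated material. The fallback sets out from 5 and returns at 7 by cross-coupling and hydroboration. Suzuki–Miyaura vinylation of 5 (potassium vinyltrifluoroborate, PdCl2(dppf), K3PO4, THF/H2O, 80 °C) gives (4aR,8aS)-1-ethenyl-2,5,5,8a-tetramethyl-3,4,4a,5,6,8a-hexahydronaphthalene F5. Hydroboration of its monosubstituted vinyl group with 9-BBN (THF, 0 °C to rt) should give 9-{2-[(4aR,8aS)-2,5,5,8a-tetramethyl-3,4,4a,5,6,8a-hexahydronaphthalen-1-yl]ethyl}-9-borabicyclo[3.3.1]nonane F6, the ring alkenes being far less reactive. Oxidation (NaOH, H2O2) gives 7.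

Step 8. The E selectivity in forming the trisubstituted C13=C14 alkene from an α-branched phosphonate may be incomplete, and the isomers may be hard to separate. The fallback sets out from 9 and returns at 12 through a stabilised phosphorane. Iodide 9 alkylates ethyl (triphenylphosphoranylidene)acetate (MeCN, reflux) to give {1-ethoxy-1-oxo-4-[(4aR,8aS)-2,5,5,8a-tetramethyl-3,4,4a,5,6,7,8,8a-octahydronaphthalen-1-yl]butan-2-yl}triphenylphosphonium iodide F7. Aqueous NaOH converts it into ethyl 4-[(4aR,8aS)-2,5,5,8a-tetramethyl-3,4,4a,5,6,7,8,8a-octahydronaphthalen-1-yl]-2-(triphenyl-λ5-phosphanylidene)butanoate F8. Wittig reaction of this ylide with 11 (toluene, 80 °C) should give 12 with the high E preference typical of α-substituted ester ylides.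

Further compounds
F1 | step 3 | 3-methyl-5-[(1R)-2,6,6-trimethylcyclohex-2-en-1-yl]pent-1-yn-3-ol | CC1=CCCC(C)(C)[C@H]1CCC(C)(O)C#C
F2 | step 3 | methyl 3-methyl-5-[(1R)-2,6,6-trimethylcyclohex-2-en-1-yl]pent-1-yn-3-yl carbonate | CC1=CCCC(C)(C)[C@H]1CCC(C)(OC(=O)OC)C#C
F3 | step 3 | methyl 4-methyl-6-[(1R)-2,6,6-trimethylcyclohex-2-en-1-yl]hexa-2,3-dienoate | CC1=CCCC(C)(C)[C@H]1CCC(C)=C=CC(=O)OC
F4 | step 3 | methyl 2-[(4aR,8aS)-2,5,5,8a-tetramethyl-3,4,4a,5,6,7,8,8a-octahydronaphthalen-1-yl]acetate | CC1=C(CC(=O)OC)[C@@]2(C)CCCC(C)(C)[C@H]2CC1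
F5 | step 4 | (4aR,8aS)-1-ethenyl-2,5,5,8a-tetramethyl-3,4,4a,5,6,8a-hexahydronaphthalene | CC1=C(C=C)[C@@]2(C)C=CCC(C)(C)[C@H]2CC1
F6 | step 4 | 9-{2-[(4aR,8aS)-2,5,5,8a-tetramethyl-3,4,4a,5,6,8a-hexahydronaphthalen-1-yl]ethyl}-9-borabicyclo[3.3.1]nonane | CC1=C(CCB3C4CCCC3CCC4)[C@@]2(C)C=CCC(C)(C)[C@H]2CC1
F7 | step 8 | {1-ethoxy-1-oxo-4-[(4aR,8aS)-2,5,5,8a-tetramethyl-3,4,4a,5,6,7,8,8a-octahydronaphthalen-1-yl]butan-2-yl}triphenylphosphonium iodide | CC1=C(CCC(C(=O)OCC)[P+](c3ccccc3)(c3ccccc3)c3ccccc3)[C@@]2(C)CCCC(C)(C)[C@H]2CC1.[I-]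
F8 | step 8 | ethyl 4-[(4aR,8aS)-2,5,5,8a-tetramethyl-3,4,4a,5,6,7,8,8a-octahydronaphthalen-1-yl]-2-(triphenyl-λ5-phosphanylidene)butanoate | CC1=C(CCC(C(=O)OCC)=P(c3ccccc3)(c3ccccc3)c3ccccc3)[C@@]2(C)CCCC(C)(C)[C@H]2CC1
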